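The trap in these flasks is to read the target's early speed and multiply it by the time.

| flask | starting material | reagent | remark | time |
|---|---|---|---|---|
| dawn | 0.075 M | 0.80 equiv | run made earlier |  |
| spring | 0.30 M | 0.80 equiv | run made earlier |  |
| alder | 0.15 M | 0.800 equiv |  | 4.0 min |
| ash | 0.15 M | 0.800 equiv |  | 6.0 min |
| oak | 0.15 M | 0.800 equiv |  | 10 min |

| run | time / min | isomer of the product / % | target / % | tautomer / % | starting material / % |
|---|---|---|---|---|---|
| dawn | 0.833 | 5 | 1 | 60 | 27 |
| dawn | 1.50 | 2 | 6 | 70 | 11 |
| dawn | 2.50 | 1 | 11 | 67 | 7 |
| dawn | 3.00 | 0 | 16 | 67 | 6 |
| dawn | 4.00 | 2 | 19 | 65 | 6 |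
| dawn | 5.00 | 3 | 21 | 61 | 5 |
| spring | 0.417 | 4 | 5 | 36 | 40 |
| spring | 0.667 | 6 | 7 | 42 | 27 |
| spring | 1.00 | 4 | 9 | 46 | 15 |
| spring | 2.00 | 10 | 19 | 44 | 7 |
| spring | 3.00 | 11 | 30 | 35 | 4 |
| spring | 5.00 | 9 | 40 | 27 | 5 |

(readings scatter by 1.5 percentage points)

* which of these there is most of at the end, counted by the starting material in it, alder (tautomer / starting material / isomer of the product / target)
* which of these there is most of at the end, counted by the starting material in it, ash (tautomer / starting material / isomer of the product / target)
* which of these there is most of at the end, counted by the starting material in it, oak (tautomer / starting material / isomer of the product / target)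
* the largest of these amounts at the end, in percent of the starting material charged, alder
* the largest of these amounts at the end, in percent of the starting material charged, ash
* the largest of these amounts at the end, in percent of the starting material charged, oak



The runs show starting material filling the tautomer within about 1.00 min, then tautomer and reagent giving target, with a little isomer of the product beside it. Target speed is therefore read as a constant times tautomer times the fraction of reagent left. In spring, target climbs 0.105 min⁻¹ around 2.00 min, with tautomer at 44% and 63.7% of the reagent left, so the constant reads 0.374 min⁻¹. In dawn, 0.0429 min⁻¹ around 3.00 min, with tautomer at 67% and 80.0% of the reagent left, gives 0.0800 min⁻¹.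

The charge 0.15 M lies midway between the two runs in logarithms, so the midpoint there gives a constant of 0.173 min⁻¹. The same midpoint of tautomer plus target at the last readings gives a pool of 74.1%. Reagent left over from the isomer of the product, on the same count, is 74.8%, so the two partners are matched. Reagent charge over constant times pool gives 6.24 min: this is the pairing time, the time in which matched partners fall to half of their opening amount, a second-order half-life.

Speed opens at pool over pairing time, 0.119 min⁻¹, counted from 1.00 min. Each partner then falls by a factor of one plus elapsed time over pairing time. For oak that factor is 2.44, or 0.387 in powers of ten. Tautomer and reagent together take 0.775 powers of ten off the speed, which the reckoning closes at 0.0200 min⁻¹. Mean speed sits midway in logarithms, so the reckoning gives oak a gain of 43.8% of target, not the 107% of the trap, and leaves oak 30.3% of tautomer. It leaves alder 50.1% of tautomer and ash 41.1%, with the target of ash reckoned at 33.0%.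

The forecast has tautomer at 48% in alder, tautomer at 38% in ash, “close to the crossover, with tautomer narrowly ahead”, and target at 44% in oak, its ash figure standing 3.1 percentage points under the reckoning here.

The flasks give tautomer at 48.0% in alder, tautomer at 40.1% in ash and target at 44.9% in oak.

    starting material ⇌ tautomer (K = 9.80, k = 0.0250 s⁻¹)
    starting material + reagent → isomer of the product (k = 0.0130 L mol⁻¹ s⁻¹)
    reagent + tautomer → target (k = 0.0240 L mol⁻¹ s⁻¹)
    2 starting material → homo dimer (k = 0.0280 L mol⁻¹ s⁻¹)

In ash, each step taken net, tautomer was made 11.7 times as fast as it was used at 0.359 min, and by 3.00 min the step from starting material had 99.2% of its turnover up to the asked time behind it. Reagent and tautomer ran on in ash, with half of their turnover up to that time done by 2.41 min. The pairing time put the tautomer of oak at 30.3% against 30.3%, and that of alder at 50.1% against 48.0%. A flask like ash but with 1.40 equiv of reagent sets that charge against a pool of 74.1%: rescaled to it, the pairing time becomes a decay time of 3.30 min. With reagent ending at 56.8% of its charge and its mean taken midway in logarithms, that reckons 23.7% of tautomer, and this flask holds 23.2%.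

All runs are simulated for substances that don't exist; scatter was added.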